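**Plan**

1. Retrosynthetic cuts, in order: the lactone O–C16 bond and C12–C13 (syn-aldol of a C12 aldehyde with a C13–C16 acyl unit); then C4–C5 and C9–C10 in one operation (oxidative radical bicyclisation); then C1–C2 (acetoacetate dianion allylation); then C11–C12 (one-carbon homologation of geranyl bromide).
2. Enabling feature: in ring A the C3 hydroxyl and the C19 hydroxymethyl flank quaternary C4 as a 1,3-dioxygen pair, i.e. a reduced α-methyl β-keto ester. C10 and C8 each carry a one-carbon branch (C20, C17), so a C4 radical can run 6-endo/6-endo through a 1,5-diene. The exocyclic C8=C17 methylene is the footprint of oxidative termination at a tertiary C8 radical.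
3. Forward order: homologated geranyl chain (C12 as pivalate) → terminal allylic bromide → keto ester polyene → ring A, then ring B, in one step → reduction to the 3,12,19-triol → 3,19-acetonide and C12 aldehyde → aldol → acid, which deprotects and closes the lactone ring last.
4. Stereochemistry: C4, C5, C9, C10 relative from chair–chair folding of the E,E-diene, absolute from a (+)-8-phenylmenthyl ester; C3 from axial hydride delivery; C12 and C13 from an (R)-4-benzyloxazolidinone syn-aldol; C14 from an (S)-malic-acid-derived dioxolane.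

Key step: step 8

Remark: labdane numbering (C1–C20) is used for the decalin compounds and the side chain. The acyclic α-methyl β-keto esters 9 and 11 are C4-epimer mixtures, which is inconsequential because C4 becomes a planar radical in step 8.

**Route**

Step 1
Reactants: 1 geranyl bromide
Product: 2 [(3E)-4,8-dimethylnona-3,7-dien-1-yl](isopropoxy)dimethylsilane
Conditions: ClMgCH2SiMe2(Oi-Pr) (from ClCH2SiMe2(Oi-Pr), Mg, THF), Li2CuCl4 (cat.), THF, −20 to 0 °C
Reagents that add atoms: (isopropoxydimethylsilyl)methylmagnesium chloride, CC(C)O[Si](C)(C)C[Mg]Cl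
Why: Copper-catalysed allylic cross-coupling of a Grignard reagent (Li2CuCl4 in THF) should substitute the primary allylic bromide at C11 without allylic transposition and with retention of the E alkene, the silylmethyl group serving as a masked hydroxymethyl (C12) unit; no stereocenter is formed.

Step 2
Reactants: 2 [(3E)-4,8-dimethylnona-3,7-dien-1-yl](isopropoxy)dimethylsilane
Product: 3 homogeraniol
Conditions: 30% H2O2, KF, KHCO3, THF/MeOH, rt
Reagents that add atoms: hydrogen peroxide, OO
Why: Tamao–Fleming oxidation replaces the C–Si bond of the alkoxysilane by C–OH with peroxide under fluoride/bicarbonate activation, conditions that leave trisubstituted alkenes untouched.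

Step 3
Reactants: 3 homogeraniol
Product: 4 homogeranyl pivalate
Conditions: t-BuCOCl, pyridine, DMAP (cat.), CH2Cl2, 0 °C to rt
Reagents that add atoms: pivaloyl chloride, CC(C)(C)C(=O)Cl
Why: Acylation of the primary alcohol gives a hindered ester that should withstand the allylic oxidation, the bromination, the dianion and acetic acid, and is removed together with the other esters by LiAlH4 in step 9.

Step 4
Reactants: 4 homogeranyl pivalate
Product: 5 (3E,7E)-9-hydroxy-4,8-dimethylnona-3,7-dien-1-yl pivalate
Conditions: SeO2 (cat.), t-BuOOH, salicylic acid (cat.), CH2Cl2, 0 °C to rt, stopped at partial conversion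
Reagents that add atoms: selenium dioxide (catalytic oxygen carrier), O=[Se]=O; tert-butyl hydroperoxide (terminal oxidant), CC(C)(C)OO
Why: Riley-type allylic oxidation (ene reaction, then [2,3]-sigmatropic shift) should hydroxylate the E methyl group of the terminal isopropylidene unit, the most accessible trisubstituted alkene, and give the E allylic alcohol at C1.

Step 5
Reactants: 5 (3E,7E)-9-hydroxy-4,8-dimethylnona-3,7-dien-1-yl pivalate
Product: 6 (3E,7E)-9-bromo-4,8-dimethylnona-3,7-dien-1-yl pivalate
Conditions: CBr4, PPh3, CH2Cl2, −20 to 0 °C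
Reagents that add atoms: carbon tetrabromide, BrC(Br)(Br)Br
Why: Appel bromination converts the primary allylic alcohol into the bromide under neutral conditions at low temperature, which should avoid allylic transposition and loss of E geometry.

Step 6
Reactants: 7 (+)-8-phenylmenthol; 8 ethyl 2-methyl-3-oxobutanoate
Product: 9 (1S,2R,5S)-8-phenylmenthyl 2-methyl-3-oxobutanoate
Conditions: DMAP (cat.), toluene, reflux, 4 Å molecular sieves (removal of EtOH)
Reagents that add atoms: none
Why: DMAP-catalysed transesterification of an enolisable β-keto ester with a hindered secondary alcohol is driven by removal of ethanol and installs the chiral ester that later controls the face of the C4 radical; the α-carbon is formed as both epimers, which is of no consequence.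

Step 7
Reactants: 9 (1S,2R,5S)-8-phenylmenthyl 2-methyl-3-oxobutanoate; 6 (3E,7E)-9-bromo-4,8-dimethylnona-3,7-dien-1-yl pivalate
Product: 11 (1S,2R,5S)-8-phenylmenthyl (6E,10E)-2,6,10-trimethyl-3-oxo-13-(pivaloyloxy)trideca-6,10-dienoate, via sodium lithium dianion 10 (not isolated)
Conditions: NaH, THF, 0 °C; n-BuLi, 0 °C; then 6, −78 to 0 °C; cold 1 M HCl work-up
Reagents that add atoms: none
Why: Acetoacetate dianion alkylation (Weiler type): the terminal carbanion of the dianion is the more nucleophilic site and should displace the primary allylic bromide by SN2 to form the C1–C2 bond faster than it attacks the hindered pivalate.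

Step 8
Reactants: 11 (1S,2R,5S)-8-phenylmenthyl (6E,10E)-2,6,10-trimethyl-3-oxo-13-(pivaloyloxy)trideca-6,10-dienoate
Product: 12 (1S,2R,5S)-8-phenylmenthyl (4S,5S,9R,10S)-3-oxo-12-(pivaloyloxy)-13,14,15,16-tetranorlabd-8(17)-en-19-oate
Conditions: Mn(OAc)3·2H2O (2.2 equiv), Cu(OAc)2·H2O (1 equiv), degassed AcOH, 25 °C
Reagents that add atoms: none
Why: Mn(OAc)3 oxidises the enol of the α-methyl β-keto ester to the C4 radical, which adds to C5 and passes the spin to C10, which adds to C9 (this makes the C9–C10 bond) and passes it to C8, where Cu(OAc)2 captures the tertiary radical as an alkylcopper species (formally trivalent copper) that loses a hydrogen from the C17 methyl group by β-hydride elimination to give the C8=C17 methylene. The closest known reaction type is the Mn(OAc)3/Cu(OAc)2 oxidative free-radical polyene cyclisation of α-substituted β-keto esters, combined with facial control by an 8-phenylmenthyl ester. Ring A and ring B both close 6-endo-trig, which is secured by the C20 and C17 methyl branches because attack at the unsubstituted alkene carbons C5 and C9 leads to tertiary radicals whereas 5-exo attack would not. C4 is set by the radical reacting in its dipole-minimised rotamer with the ester carbonyl turned away from the ketone oxygen, which puts the ester axial and cis to C20 and the C18 methyl equatorial, while the trans ring fusion at C5/C10 and the equatorial C11 chain at C9 follow from the chair–chair folding of the E,E-diene. The absolute sense rests on the phenyl ring of the (1S,2R,5S)-auxiliary, which stacks over one face of the planar C4 radical so that C5 should bond from the open face and give the 4S,5S,9R,10S series. The step therefore needs facial selectivity at C4 and exo-selective termination at C8, the first supplied by the auxiliary and the second by the preference of the copper-mediated elimination for the less substituted alkene.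

Step 9
Reactants: 12 (1S,2R,5S)-8-phenylmenthyl (4S,5S,9R,10S)-3-oxo-12-(pivaloyloxy)-13,14,15,16-tetranorlabd-8(17)-en-19-oate
Product: 13 (3R,4R,5S,9R,10S)-13,14,15,16-tetranorlabd-8(17)-ene-3,12,19-triol
Conditions: LiAlH4 (excess), THF, 0 °C to reflux; Fieser work-up
Reagents that add atoms: none
Why: LiAlH4 reduces the C3 ketone by axial hydride delivery from the face opposite the axial C19 ester and the C20 methyl group, which should give the equatorial 3-hydroxyl cis to C19 (3R), and then cleaves the auxiliary ester to the C19 carbinol and the pivalate to the C12 alcohol, returning 8-phenylmenthol.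

Step 10
Reactants: 13 (3R,4R,5S,9R,10S)-13,14,15,16-tetranorlabd-8(17)-ene-3,12,19-triol
Product: 14 3,19-O-isopropylidene derivative of triol 13 (C12 hydroxyl free)
Conditions: 2,2-dimethoxypropane, PPTS (cat.), acetone, rt; then MeOH
Reagents that add atoms: 2,2-dimethoxypropane, COC(C)(C)OC
Why: Acid-catalysed transketalisation gives the six-membered 1,3-dioxane of the C3/C19 1,3-diol under thermodynamic control, while any mixed ketal at the primary C12 hydroxyl is cleaved on the methanol quench.

Step 11
Reactants: 14 3,19-O-isopropylidene derivative of triol 13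
Product: 15 3,19-O-isopropylidene-3,19-dihydroxy-13,14,15,16-tetranorlabd-8(17)-en-12-al
Conditions: Dess–Martin periodinane, NaHCO3, CH2Cl2, 0 °C to rt
Reagents that add atoms: none
Why: Dess–Martin oxidation converts the primary C12 alcohol into the aldehyde under buffered non-acidic conditions that spare the acetonide and the exocyclic alkene and do not epimerise C9.

Step 12
Reactants: 16 methyl (S)-2-(2,2-dimethyl-1,3-dioxolan-4-yl)acetate
Product: 17 (S)-2-(2,2-dimethyl-1,3-dioxolan-4-yl)acetic acid
Conditions: LiOH·H2O, THF/H2O, 0 °C to rt; then cold 1 M HCl to pH 4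
Reagents that add atoms: lithium hydroxide (carboxyl oxygen), [Li+].[OH-]
Why: Saponification of the methyl ester with LiOH and careful acidification in the cold gives the acid without loss of the acetonide or of the C14 configuration.

Step 13
Reactants: 17 (S)-2-(2,2-dimethyl-1,3-dioxolan-4-yl)acetic acid; 18 (R)-4-benzyl-1,3-oxazolidin-2-one
Product: 20 (R)-4-benzyl-3-[2-((S)-2,2-dimethyl-1,3-dioxolan-4-yl)acetyl]-1,3-oxazolidin-2-one, via mixed pivalic anhydride 19 (not isolated)
Conditions: t-BuCOCl, Et3N, THF, −20 °C; then 18, LiCl, −20 °C to rt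
Reagents that add atoms: none
Why: N-acylation of the oxazolidinone through the mixed pivalic anhydride with LiCl and Et3N is the standard one-flask method and attacks the less hindered carbonyl of the anhydride.

Step 14
Reactants: 20 (R)-4-benzyl-3-[2-((S)-2,2-dimethyl-1,3-dioxolan-4-yl)acetyl]-1,3-oxazolidin-2-one; 15 3,19-O-isopropylidene-3,19-dihydroxy-13,14,15,16-tetranorlabd-8(17)-en-12-al
Product: 22 (12S,13S,14S) syn-aldol adduct (N-acyl oxazolidinone; 3,19- and 14,15-acetonides), via Z-dibutylboron enolate 21 (not isolated)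
Conditions: Bu2BOTf, i-Pr2NEt, CH2Cl2, −78 to 0 °C; then 15, −78 to 0 °C; pH 7 buffer, MeOH, 30% H2O2, 0 °C
Reagents that add atoms: none
Why: Evans syn-aldol: soft enolisation with Bu2BOTf gives the Z boron enolate, which reacts through a Zimmerman–Traxler chair on the enolate face opposite the benzyl group of the (R)-auxiliary and so should set C12 (S) and C13 (S) with the 12,13-syn relation under auxiliary control, C14 being carried from the chiral pool.

Step 15
Reactants: 22 (12S,13S,14S) syn-aldol adduct
Product: 24 target lactone CNP0113086.2, via tetraol imide 23 (not isolated)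
Conditions: AcOH/H2O/THF (3:1:1), 45 °C
Reagents that add atoms: none
Why: Aqueous acetic acid hydrolyses both isopropylidene ketals, and the freed primary C15 hydroxyl should then attack the imide carbonyl in a 5-exo-trig acyl transfer that closes the γ-lactone and expels the oxazolidinone, leaving C13 and C14 trans without touching any stereocenter.

**Compound list**

1 | geranyl bromide, (2E)-1-bromo-3,7-dimethylocta-2,6-diene | CC(C)=CCC/C(C)=C/CBr | starting material
2 | [(3E)-4,8-dimethylnona-3,7-dien-1-yl](isopropoxy)dimethylsilane | CC(C)=CCC/C(C)=C/CC[Si](C)(C)OC(C)C | intermediate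
3 | homogeraniol, (3E)-4,8-dimethylnona-3,7-dien-1-ol | CC(C)=CCC/C(C)=C/CCO | intermediate
4 | homogeranyl pivalate, (3E)-4,8-dimethylnona-3,7-dien-1-yl 2,2-dimethylpropanoate | CC(C)=CCC/C(C)=C/CCOC(=O)C(C)(C)C | intermediate
5 | (3E,7E)-9-hydroxy-4,8-dimethylnona-3,7-dien-1-yl pivalate | OC/C(C)=C/CC/C(C)=C/CCOC(=O)C(C)(C)C | intermediate
6 | (3E,7E)-9-bromo-4,8-dimethylnona-3,7-dien-1-yl pivalate | BrC/C(C)=C/CC/C(C)=C/CCOC(=O)C(C)(C)C | intermediate
7 | (+)-8-phenylmenthol, (1S,2R,5S)-5-methyl-2-(2-phenylpropan-2-yl)cyclohexan-1-ol | O[C@H]1C[C@@H](C)CC[C@@H]1C(C)(C)c1ccccc1 | starting material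
8 | ethyl 2-methyl-3-oxobutanoate (racemic) | CCOC(=O)C(C)C(C)=O | starting material
9 | (1S,2R,5S)-8-phenylmenthyl 2-methyl-3-oxobutanoate (both α-epimers) | CC(=O)C(C)C(=O)O[C@H]1C[C@@H](C)CC[C@@H]1C(C)(C)c1ccccc1 | intermediate
10 | sodium lithium dianion of 9 (α,γ-dicarbanion form) | [Li+].[Na+].[CH2-]C(=O)[C-](C)C(=O)O[C@H]1C[C@@H](C)CC[C@@H]1C(C)(C)c1ccccc1 | intermediate
11 | (1S,2R,5S)-8-phenylmenthyl (6E,10E)-2,6,10-trimethyl-3-oxo-13-(pivaloyloxy)trideca-6,10-dienoate (both C2 epimers) | CC(C)(C)C(=O)OCC/C=C(\C)CC/C=C(\C)CCC(=O)C(C)C(=O)O[C@H]1C[C@@H](C)CC[C@@H]1C(C)(C)c1ccccc1 | intermediate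
12 | (1S,2R,5S)-8-phenylmenthyl (4S,5S,9R,10S)-3-oxo-12-(pivaloyloxy)-13,14,15,16-tetranorlabd-8(17)-en-19-oate; trans-decalin, C19 ester axial and cis to C20, C18 methyl equatorial, C11 chain equatorial | C=C1CC[C@@H]2[C@](C)(C(=O)O[C@H]3C[C@@H](C)CC[C@@H]3C(C)(C)c3ccccc3)C(=O)CC[C@@]2(C)[C@@H]1CCOC(=O)C(C)(C)C | intermediate
13 | (3R,4R,5S,9R,10S)-13,14,15,16-tetranorlabd-8(17)-ene-3,12,19-triol, i.e. (1R,2R,4aS,5R,8aS)-5-(2-hydroxyethyl)-1-(hydroxymethyl)-1,4a-dimethyl-6-methylidenedecahydronaphthalen-2-ol | C=C1CC[C@@H]2[C@](C)(CO)[C@H](O)CC[C@@]2(C)[C@@H]1CCO | intermediate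
14 | 3,19-O-isopropylidene derivative of 13 (1,3-dioxane across O3 and O19; C12 hydroxyl free) | C=C1CC[C@@H]2[C@]3(C)COC(C)(C)O[C@@H]3CC[C@@]2(C)[C@@H]1CCO | intermediate
15 | 3,19-O-isopropylidene-3,19-dihydroxy-13,14,15,16-tetranorlabd-8(17)-en-12-al | C=C1CC[C@@H]2[C@]3(C)COC(C)(C)O[C@@H]3CC[C@@]2(C)[C@@H]1CC=O | intermediate
16 | methyl (S)-2-(2,2-dimethyl-1,3-dioxolan-4-yl)acetate | COC(=O)C[C@H]1COC(C)(C)O1 | starting material
17 | (S)-2-(2,2-dimethyl-1,3-dioxolan-4-yl)acetic acid | OC(=O)C[C@H]1COC(C)(C)O1 | intermediate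
18 | (R)-4-benzyl-1,3-oxazolidin-2-one | O=C1N[C@H](Cc2ccccc2)CO1 | starting material
19 | (S)-2-(2,2-dimethyl-1,3-dioxolan-4-yl)acetic pivalic anhydride | CC(C)(C)C(=O)OC(=O)C[C@H]1COC(C)(C)O1 | intermediate
20 | (R)-4-benzyl-3-[2-((S)-2,2-dimethyl-1,3-dioxolan-4-yl)acetyl]-1,3-oxazolidin-2-one | O=C(C[C@H]1COC(C)(C)O1)N1[C@H](Cc2ccccc2)COC1=O | intermediate
21 | Z-dibutylboron enolate of 20 (O–B cis to the dioxolanyl carbon) | CCCCB(CCCC)O/C(=C\[C@H]1COC(C)(C)O1)N1[C@H](Cc2ccccc2)COC1=O | intermediate
22 | (12S,13S,14S) syn-aldol adduct: C12 carbinol, C13 bearing the (S)-dioxolane and the N-acyl (R)-4-benzyloxazolidinone, 3,19-acetonide retained | C=C1CC[C@@H]2[C@]3(C)COC(C)(C)O[C@@H]3CC[C@@]2(C)[C@@H]1C[C@H](O)[C@@H]([C@H]1COC(C)(C)O1)C(=O)N1[C@H](Cc2ccccc2)COC1=O | intermediate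
23 | tetraol imide (3,12,14,15,19-pentahydroxy acyl oxazolidinone after loss of both acetonides) | C=C1CC[C@@H]2[C@](C)(CO)[C@H](O)CC[C@@]2(C)[C@@H]1C[C@H](O)[C@@H]([C@H](O)CO)C(=O)N1[C@H](Cc2ccccc2)COC1=O | intermediate
24 | (3S,4S)-4-hydroxy-3-{(1S)-1-hydroxy-2-[(1R,4aS,5R,6R,8aS)-6-hydroxy-5-(hydroxymethyl)-5,8a-dimethyl-2-methylidenedecahydronaphthalen-1-yl]ethyl}oxolan-2-one (CNP0113086.2) | C=C1CC[C@@H]2[C@](C)(CO)[C@H](O)CC[C@@]2(C)[C@@H]1C[C@H](O)[C@@H]1C(=O)OC[C@H]1O | target

**Totals and risks**

Total step count: 15. Longest linear sequence: 12 steps (steps 1–5, 7–11, 14, 15).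

Steps most likely to fail:

1. Step 8. The facial discrimination by the auxiliary may be poor, or may run in the opposite sense if the radical reacts through another carbonyl rotamer, and termination may give endocyclic alkene isomers. The fallback sets out from bromide 6 and returns at triol 13. The dianion of the achiral ester 8 (NaH, then n-BuLi) is alkylated with 6 to give ethyl (6E,10E)-2,6,10-trimethyl-3-oxo-13-(pivaloyloxy)trideca-6,10-dienoate F1. Cyclisation with Mn(OAc)3·2H2O and Cu(OAc)2·H2O in AcOH should give the racemic bicyclic ethyl keto ester F2, whose relative configuration depends on the substrate alone. A Corey–Bakshi–Shibata reduction with (S)-Me-CBS and catecholborane, run to about half conversion, should act as a kinetic resolution: the (4S,5S,9R,10S) enantiomer is the matched one (catalyst and axial attack both lead to 3R) and should give the equatorial hydroxy ester F3, while its mirror image remains largely as ketone. After chromatographic separation, LiAlH4 converts F3 into 13.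

2. Step 14. β-Elimination of the dioxolane oxygen from the enolate, or erosion of auxiliary control by the adjacent C14 stereocenter, may intervene. The fallback sets out from aldehyde 15 and returns at target 24. Commercial (S)-3-hydroxy-γ-butyrolactone is silylated (TBSCl, imidazole) to (S)-4-(tert-butyldimethylsilyloxy)oxolan-2-one F4. Its lithium enolate (LiN(i-Pr)2, THF, −78 °C) adds to 15 anti to the silyloxy group to give the 13,14-trans aldol adducts F5 as a C12 epimer mixture. Dess–Martin oxidation gives the β-keto lactone F6. Chelation-controlled reduction with Zn(BH4)2 in Et2O, with hydride entering the zinc chelate from the side of H13, should give the 12S syn alcohol F7. Aqueous HF in MeCN then removes the silyl group and the acetonide to give 24.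

3. Step 4. The oxidant may attack the internal C8=C9 alkene or over-oxidise the product to the enal. The fallback sets out from pivalate 4 and returns at allylic alcohol 5. Terminal-selective bromohydrin formation (NBS, THF/H2O, 0 °C) gives bromohydrin F8, and brief K2CO3 in MeOH closes the terminal epoxide F9. H5IO6 cleaves F9 to (3E)-4-methyl-7-oxohept-3-en-1-yl pivalate F10. An E-selective Wittig reaction with Ph3P=C(CH3)CO2Et gives the enoate F11, and i-Bu2AlH (2 equiv, CH2Cl2, −78 °C) should reduce the conjugated ethyl ester in preference to the hindered pivalate to give 5.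

**Further compounds**

F1 | step 8 | ethyl (6E,10E)-2,6,10-trimethyl-3-oxo-13-(pivaloyloxy)trideca-6,10-dienoate | CCOC(=O)C(C)C(=O)CC/C(C)=C/CC/C(C)=C/CCOC(=O)C(C)(C)C
F2 | step 8 | racemic ethyl 3-oxo-12-(pivaloyloxy)-13,14,15,16-tetranorlabd-8(17)-en-19-oate (relative configuration as in 12; one enantiomer drawn) | C=C1CC[C@@H]2[C@](C)(C(=O)OCC)C(=O)CC[C@@]2(C)[C@@H]1CCOC(=O)C(C)(C)C
F3 | step 8 | ethyl (3R,4S,5S,9R,10S)-3-hydroxy-12-(pivaloyloxy)-13,14,15,16-tetranorlabd-8(17)-en-19-oate | C=C1CC[C@@H]2[C@](C)(C(=O)OCC)[C@H](O)CC[C@@]2(C)[C@@H]1CCOC(=O)C(C)(C)C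
F4 | step 14 | (S)-4-(tert-butyldimethylsilyloxy)oxolan-2-one | O=C1C[C@H](O[Si](C)(C)C(C)(C)C)CO1
F5 | step 14 | 13,14-trans aldol adducts of 15 and F4 (C12 epimers; 3,19-acetonide, 14-O-TBS) | C=C1CC[C@@H]2[C@]3(C)COC(C)(C)O[C@@H]3CC[C@@]2(C)[C@@H]1CC(O)[C@@H]1C(=O)OC[C@H]1O[Si](C)(C)C(C)(C)C
F6 | step 14 | 12-oxo lactone (β-keto lactone; 3,19-acetonide, 14-O-TBS) | C=C1CC[C@@H]2[C@]3(C)COC(C)(C)O[C@@H]3CC[C@@]2(C)[C@@H]1CC(=O)[C@@H]1C(=O)OC[C@H]1O[Si](C)(C)C(C)(C)C
F7 | step 14 | (12S,13S,14S)-12-hydroxy lactone (3,19-acetonide, 14-O-TBS) | C=C1CC[C@@H]2[C@]3(C)COC(C)(C)O[C@@H]3CC[C@@]2(C)[C@@H]1C[C@H](O)[C@@H]1C(=O)OC[C@H]1O[Si](C)(C)C(C)(C)C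
F8 | step 4 | (3E)-7-bromo-8-hydroxy-4,8-dimethylnon-3-en-1-yl pivalate (racemic) | CC(C)(O)C(Br)CC/C(C)=C/CCOC(=O)C(C)(C)C
F9 | step 4 | (3E)-6-(3,3-dimethyloxiran-2-yl)-4-methylhex-3-en-1-yl pivalate (racemic) | CC1(C)OC1CC/C(C)=C/CCOC(=O)C(C)(C)C
F10 | step 4 | (3E)-4-methyl-7-oxohept-3-en-1-yl pivalate | O=CCC/C(C)=C/CCOC(=O)C(C)(C)C
F11 | step 4 | ethyl (2E,6E)-2,6-dimethyl-9-(pivaloyloxy)nona-2,6-dienoate | CCOC(=O)/C(C)=C/CC/C(C)=C/CCOC(=O)C(C)(C)C
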